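## Analysis of the target

The target 33 is a (2S)-flavanone. Ring A is a phloroglucinol unit with free hydroxyls at C5 and C7, ring C is the dihydropyranone O1–C2–C3–C4 fused at C8a and C4a, ring B at C2 is a 4-hydroxy-2-methoxyphenyl group, and C8 carries a hydrated lavandulyl chain, CH2–CH(isopropenyl)–CH2CH2–C(OH)Me2. There are two stereocentres, C2 (S) and the chain carbon C2'' (R); C8, C8a, O1 and the benzylic CH2 lie between them, so neither can direct the other and each must be set on its own. In space, C2'' (R) corresponds to (S)-lavandulol (the descriptor changes only because CH2OH becomes CH2Ar), so neither the racemic nor the natural (R)-alcohol of commerce can supply it. The sensitive groups are the flavanone (base opens it to the chalcone and racemises C2), the 4'-hydroxyl para to C2 (acid can ionise C2–O1), the isopropenyl group and tertiary alcohol (strong acid, hydrogenation) and four phenols (late oxidants). The hard points are placing a non-allylic, β-branched alkyl group at C8 and not C6, making C2 in one absolute sense on a 5,7-dioxygenated ring, and telling apart the three phloroglucinol oxygens and the two alkenes of a lavandulyl precursor. The strategy rests on ring C: O1=C8a–C4a=C4 is a four-atom oxadiene once ring A is written as the ortho-quinone methide of a salicylaldehyde, C2=C3 with its aryl group is the styrene 27, and an oxygen kept on C4 through the cycloaddition later becomes the ketone.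

## Retrosynthetic reasoning

**33 from 32.** The last operation only removes four silyl ethers (O5, O7, O4' and the tertiary oxygen). Silicon is the only protecting-group class at the end, because buffered fluoride is the one deprotection that the base-labile flavanone and the acid-labile isopropenyl and tertiary alcohol groups all tolerate.

**32 from 31, 30 and 29.** The C4 carbonyl is traced back to a C4 methoxy group: oxidation of the flavan-4-ol 31, which comes from solvolysis of the benzylic methyl ether 30. Before that the 4'-hydroxyl of 29 is silylated, since a free para-hydroxyl would help acid open C2–O1 and would not survive the oxidant. The gain is that ring C is formed without a carbonyl at C4, so the chalcone pathway is never opened while C2 is being set.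

**29 from 25 and 27 through 28.** O1–C2 and C3–C4 are cut together. These are the two bonds that close ring C and create C2, and cutting them leaves two fragments of similar size, each with one aromatic ring. Cuts at C2–C1' or C4–C4a would leave C2 to a separate step. The forward reaction must ionise the acetal 25 to the quinone methide 28 under a chiral acid, add 27 with O1 going to the benzylic carbon, and fix C2 as S.

**25 from 23 and 24; 23 from 22 and 20.** The acetal comes from the aldehyde 23 and the orthoformate 24. The pattern of 23 (C8a hydroxyl free, O5 and O7 silylated) makes the regiochemistry of the cycloaddition automatic. It is reached from 20 by removing both methoxymethyl ethers (22) and silylating the one hydroxyl that is not hydrogen-bonded to the aldehyde.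

**20 from 18 through 19.** The C4a–C4 bond is cut. Arene 18 is symmetric about its C8–C5 axis, so its two open ring positions are the same. The formyl group therefore ends up between the O5 silyl ether and the oxygen that becomes O1, and that oxygen is next to the alkylated carbon. This is what secures C8 over C6.

**18 from 16 and 11 through 17.** The aryl–CH2 bond is cut. The chain is homoallylic, not allylic, so neither Friedel–Crafts alkylation nor a Claisen rearrangement can place it. A palladium-catalysed coupling of the alkylzinc 17 with the aryl iodide 16 does, and the stereocentre, β to the metal, cannot epimerise.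

**16 from 14, 13 and 12.** The iodine enters between the two methoxymethyl ethers by lithiation (15). The lone triisopropylsilyl group, put on 12 first, marks the oxygen that becomes O5.

**11 from 10, 9, 8 and 7; 7 from 4 and 5 through 6; 4 from 1 and 2 through 3.** The iodide comes from the diol 9. The tertiary alcohol comes from the trisubstituted alkene of 7 by way of the epoxide 8, and the same hydride step removes the auxiliary. The stereocentre is built by auxiliary-controlled α-prenylation of the dienolate 6, which gives the required spatial series directly.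

**27 from 26.** One methylenation of the aldehyde.

## Alternatives that were turned down

**Alternative 1:** Ring A is made last. Ring C and C2 are already present in the dihydropyranone–dioxinone A1, whose enol-ether carbon (future C8a) carries C8 with the side chain and the dioxinone. Heating A1 unmasks an acylketene; enolisation of the C7 ketone toward C8 gives a dienylketene (C5=C6, C7=C8, C8a=C4a), 6π-electrocyclisation forms C4a–C5, and tautomerisation gives the flavanone A2, two desilylations short of 33.
- For it: both ring A hydroxyls arise free, so the protecting-group steps on ring A disappear; C8 regiochemistry is fixed by connectivity; C2 would come from an asymmetric hetero-Diels–Alder construction of the dihydropyranone, a mature reaction class. On that last point it is stronger than the untested induction of step 16.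
- Against it: C8 of A1 is flanked by two acceptor units and a β-branched chain. Assembling it needs vinylogous enolate chemistry and C-acylation on a base-sensitive 2-aryl-dihydropyranone, which can open by β-elimination and lose C2. In the thermal step the acylketene has other outlets (O-closure of the C7 enol to a pyranone, [2+2] or ene reaction with the isopropenyl group), and the 5,7-dihydroxyflavanone formed is exposed to heat.
- Comparison: the chosen route is more convergent and keeps its one uncertain step late, with a fallback in known chemistry. Alternative 1 moves the risk into a long linear preparation of A1.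

**Alternative 2:** Ring A is cut at C8a–C8 and C6–C7 into the cyclobutenone A3 and the siloxyalkyne A4, the latter from (R)-limonene A5 (ring cleavage gives exactly the chain carbons; the methyl ketone becomes the tertiary carbinol). Heating A3 gives a vinylketene, which adds A4 by [2+2]; 4π-opening, 6π-closure and tautomerisation give the phenol A6, free only at C8a, with a silyl ether at C7 and a 4-methoxybenzyl ether at C5.
- For it: the chain stereocentre comes from the chiral pool in the correct sense from the cheap enantiomer; the tertiary alcohol is made without distinguishing two alkenes; no cross-coupling is needed; the three ring A oxygens are differentiated in one step. On all of these it is stronger than steps 1–14 here.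
- Against it: A6 still lacks C4, ring C and C2, so it solves ring A only and must be finished by the same quinone methide chemistry or another asymmetric ring C construction. A4 needs ynolate chemistry; the thermal benzannulation exposes a ketene to the isopropenyl group; the 4-methoxybenzyl ether needs an oxidant or acid that the electron-rich, acid-sensitive late intermediates tolerate poorly.
- Comparison: the chosen route accepts a longer ring A preparation from 12, but every step is routine, only silyl groups remain at the end, and all new chemistry is confined to one step.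

**Alternative 3:** Ring C is cut at C4a–C4, C4–C3 and O1–C2. A palladium-catalysed carbonylative coupling of the iodophenol A7 with the arylacetylene A8 gives an alkynyl ketone that closes 6-endo to the flavone A9; enantioselective conjugate reduction of C2=C3 would then give 32.
- For it: three bonds are made in one operation by established palladium catalysis; A9 is robust and has no C2 centre to lose; C4 is already a ketone, which saves steps 18 and 19. On those points it is stronger.
- Against it: C2 must be created by asymmetric reduction of a 2-aryl-chromone with an ortho-methoxy group and a peri silyloxy group. Hydrogenation catalysts would also saturate the isopropenyl group, hydride conjugate reductions of flavones are sluggish and prone to over-reduction at C4, and the closure can go 5-exo to an aurone. A7 needs the same oxygen differentiation of ring A as here plus a regioselective iodination, so nothing is saved there.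
- Comparison: the chosen strategy sets C2 as the ring forms, at the oxidation level of an ether, and the chain alkene never meets a reducing agent.

Key step: step 16

## Remarks before the steps

- Abbreviations: TBS = tert-butyldimethylsilyl, TIPS = triisopropylsilyl, TES = triethylsilyl, MOM = methoxymethyl.
- Assumption: the sense of induction of the phosphoric acid in step 16 cannot be deduced from precedent. The (R)-acid is written; its mirror image is to be used if it favours the (2R)-series.

## Route

Step 1
Reactants: 1 (4S)-4-benzyl-1,3-oxazolidin-2-one; 2 3-methylbut-2-enoyl chloride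
Product: 4 (4S)-4-benzyl-3-(3-methylbut-2-enoyl)-1,3-oxazolidin-2-one, via lithium oxazolidinide 3 (not isolated)
Conditions: n-BuLi, THF, −78 °C; then 2, −78 → 0 °C
Reagents that add atoms: none
Why: N-acylation of the lithiated Evans auxiliary; the base is consumed before the acid chloride is added, so no vinylketene and no deconjugated acyl group can form.

Step 2
Reactants: 4 (4S)-4-benzyl-3-(3-methylbut-2-enoyl)-1,3-oxazolidin-2-one; 5 1-bromo-3-methylbut-2-ene
Product: 7 (4S)-4-benzyl-3-[(2S)-5-methyl-2-(prop-1-en-2-yl)hex-4-enoyl]-1,3-oxazolidin-2-one, via sodium dienolate 6 (not isolated)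
Conditions: NaN(SiMe3)2, THF, −78 °C; then 5, −78 → −40 °C
Reagents that add atoms: none
Why: Evans asymmetric alkylation in its deconjugative form: γ-deprotonation of the s-cis enoyl imide gives the chelated (Z)-dienolate 6, which is alkylated at the α-carbon by the allylic bromide on the face opposite the benzyl group. This sets the (S)-centre that becomes C2'' of the target and leaves the isopropenyl group in place.

Step 3
Reactants: 7 (4S)-4-benzyl-3-[(2S)-5-methyl-2-(prop-1-en-2-yl)hex-4-enoyl]-1,3-oxazolidin-2-one
Product: 8 (4S)-4-benzyl-3-[(2S)-2-[(3,3-dimethyloxiran-2-yl)methyl]-3-methylbut-3-enoyl]-1,3-oxazolidin-2-one (both epimers at the oxirane carbon)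
Conditions: mCPBA (1.05 equiv), CH2Cl2, −20 → 0 °C
Reagents that add atoms: 3-chloroperoxybenzoic acid, O=C(OO)c1cccc(Cl)c1
Why: Prilezhaev epoxidation; the trisubstituted alkene is much more nucleophilic than the 1,1-disubstituted one, which is also deactivated inductively by the imide, so one equivalent of peracid at low temperature should take the prenyl double bond only. The new oxirane centre forms without selectivity but becomes a CH2 group in step 4.

Step 4
Reactants: 8 (4S)-4-benzyl-3-[(2S)-2-[(3,3-dimethyloxiran-2-yl)methyl]-3-methylbut-3-enoyl]-1,3-oxazolidin-2-one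
Product: 9 (2S)-5-methyl-2-(prop-1-en-2-yl)hexane-1,5-diol
Conditions: LiAlH4, THF, 0 °C → rt
Reagents that add atoms: none
Why: Hydride reduction does two jobs: reductive cleavage of the N-acyl oxazolidinone to the primary alcohol (auxiliary recovered) and SN2 opening of the epoxide at its less substituted carbon to the tertiary alcohol. The stereocentre is not touched and is no longer enolisable afterwards.

Step 5
Reactants: 9 (2S)-5-methyl-2-(prop-1-en-2-yl)hexane-1,5-diol
Product: 10 (5S)-6-iodo-2-methyl-5-(prop-1-en-2-yl)hexan-2-ol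
Conditions: I2, PPh3, imidazole, CH2Cl2, 0 °C → rt
Reagents that add atoms: iodine, II
Why: Appel-type iodination (Garegg–Samuelsson conditions); only the primary alcohol forms an alkoxyphosphonium ion that iodide can displace, and the tertiary hydroxyl does not react.

Step 6
Reactants: 10 (5S)-6-iodo-2-methyl-5-(prop-1-en-2-yl)hexan-2-ol
Product: 11 triethyl{[(5S)-6-iodo-2-methyl-5-(prop-1-en-2-yl)hexan-2-yl]oxy}silane
Conditions: Et3SiOTf, 2,6-lutidine, CH2Cl2, −78 → 0 °C
Reagents that add atoms: triethylsilyl trifluoromethanesulfonate, CC[Si](CC)(CC)OS(=O)(=O)C(F)(F)F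
Why: Silylation of a hindered tertiary alcohol with a silyl triflate; the ether masks the only acidic proton of the chain before the organozinc and organolithium steps.

Step 7
Reactants: 12 phloroglucinol
Product: 13 5-(TIPSO)benzene-1,3-diol
Conditions: TIPSCl (1 equiv), imidazole, DMF, 0 °C, 12 in threefold excess
Reagents that add atoms: triisopropylsilyl chloride, CC(C)[Si](Cl)(C(C)C)C(C)C
Why: Statistical monosilylation; the excess of the cheap triol suppresses over-silylation and washes out with water. The bulky silyl ether marks the oxygen that becomes O5 and survives organolithium reagents.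

Step 8
Reactants: 13 5-(TIPSO)benzene-1,3-diol
Product: 14 1,3-bis(methoxymethoxy)-5-(TIPSO)benzene
Conditions: MOMCl, iPr2NEt, CH2Cl2, 0 °C → rt
Reagents that add atoms: chloromethyl methyl ether, COCCl
Why: Williamson-type acetal ether formation on both phenols; the methoxymethyl ethers are the directing groups for the two lithiations that follow.

Step 9
Reactants: 14 1,3-bis(methoxymethoxy)-5-(TIPSO)benzene
Product: 16 2-iodo-1,3-bis(methoxymethoxy)-5-(TIPSO)benzene, via aryllithium 15 (not isolated)
Conditions: n-BuLi, THF, 0 °C; then I2, −78 °C → rt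
Reagents that add atoms: iodine, II
Why: Directed ortho-metalation at the position flanked by both methoxymethyl ethers, which is the most acidic and doubly coordinated site and is not shielded by the silyl group, followed by iodine quench.

Step 10
Reactants: 11 triethyl{[(5S)-6-iodo-2-methyl-5-(prop-1-en-2-yl)hexan-2-yl]oxy}silane; 16 2-iodo-1,3-bis(methoxymethoxy)-5-(TIPSO)benzene
Product: 18 2-[(2R)-5-methyl-2-(prop-1-en-2-yl)-5-(TESO)hexyl]-1,3-bis(methoxymethoxy)-5-(TIPSO)benzene, via alkylzinc iodide 17 (not isolated)
Conditions: Zn dust, LiCl, THF, 40 °C; then 16, Pd(OAc)2 (cat.), SPhos, THF, rt → 50 °C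
Reagents that add atoms: none
Why: Negishi coupling: zinc inserts into the primary C–I bond, zerovalent palladium adds oxidatively to the aryl iodide, and the bulky biarylphosphine allows transmetalation and reductive elimination at a di-ortho-substituted centre faster than β-hydride elimination. The stereocentre is β to zinc and is not affected; its descriptor changes from S to R only because the priorities change.

Step 11
Reactants: 18 2-[(2R)-5-methyl-2-(prop-1-en-2-yl)-5-(TESO)hexyl]-1,3-bis(methoxymethoxy)-5-(TIPSO)benzene
Product: 20 2,4-bis(methoxymethoxy)-3-[(2R)-5-methyl-2-(prop-1-en-2-yl)-5-(TESO)hexyl]-6-(TIPSO)benzaldehyde, via ring-lithiated arene 19 (not isolated)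
Conditions: s-BuLi, TMEDA, THF, −78 °C; then DMF, −78 °C → rt; aq. NH4Cl
Reagents that add atoms: N,N-dimethylformamide, CN(C)C=O
Why: Directed ortho-metalation and formylation; the two open ring positions are equivalent by symmetry, and each lies between a directing methoxymethyl ether and the silyloxy oxygen. The low temperature is chosen to suppress silyl migration from oxygen to carbon and allylic metalation.

Step 12
Reactants: 20 2,4-bis(methoxymethoxy)-3-[(2R)-5-methyl-2-(prop-1-en-2-yl)-5-(TESO)hexyl]-6-(TIPSO)benzaldehyde
Product: 22 2,4-dihydroxy-3-[(2R)-5-methyl-2-(prop-1-en-2-yl)-5-(TESO)hexyl]-6-(TIPSO)benzaldehyde, via bis(trimethylsilyl) ether 21 (not isolated)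
Conditions: Me3SiOTf, 2,2'-bipyridyl, CH2Cl2, 0 °C → rt; then H2O
Reagents that add atoms: none
Why: Cleavage of aromatic methoxymethyl ethers with a silyl triflate and 2,2'-bipyridyl: the acetal is activated at oxygen, the methoxymethyl unit is taken up by the pyridine base, and the aryl trimethylsilyl ethers 21 hydrolyse on contact with water. The medium is buffered and non-protic, so the aryl TIPS ether, the tertiary TES ether and the isopropenyl group should survive.

Step 13
Reactants: 22 2,4-dihydroxy-3-[(2R)-5-methyl-2-(prop-1-en-2-yl)-5-(TESO)hexyl]-6-(TIPSO)benzaldehyde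
Product: 23 4-(TBSO)-2-hydroxy-3-[(2R)-5-methyl-2-(prop-1-en-2-yl)-5-(TESO)hexyl]-6-(TIPSO)benzaldehyde
Conditions: TBSCl (1.05 equiv), imidazole, CH2Cl2, 0 °C
Reagents that add atoms: tert-butyldimethylsilyl chloride, CC(C)(C)[Si](C)(C)Cl
Why: Selective O-silylation; the hydroxyl para to the formyl group is the more acidic and is free, whereas the ortho hydroxyl is hydrogen-bonded to the carbonyl and flanked on both sides, so it stays free as the future O1.

Step 14
Reactants: 23 4-(TBSO)-2-hydroxy-3-[(2R)-5-methyl-2-(prop-1-en-2-yl)-5-(TESO)hexyl]-6-(TIPSO)benzaldehyde; 24 trimethyl orthoformate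
Product: 25 3-(TBSO)-6-(dimethoxymethyl)-2-[(2R)-5-methyl-2-(prop-1-en-2-yl)-5-(TESO)hexyl]-5-(TIPSO)phenol
Conditions: 24 (excess), pyridinium p-toluenesulfonate (cat.), CH2Cl2, rt; Et3N, concentrate, use crude
Reagents that add atoms: none
Why: Acid-catalysed acetalisation with the orthoformate as methoxy source and water scavenger. The acetal is labile, so the catalyst is neutralised and the material is taken on without chromatography; this also means step 16 sees no achiral acid.

Step 15
Reactants: 26 4-hydroxy-2-methoxybenzaldehyde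
Product: 27 3-methoxy-4-vinylphenol
Conditions: Ph3PCH3Br, KOtBu (2.5 equiv each), THF, 0 °C → rt
Reagents that add atoms: methyltriphenylphosphonium bromide, C[P+](c1ccccc1)(c1ccccc1)c1ccccc1.[Br-]
Why: Wittig methylenation with excess ylide, one equivalent being consumed by the phenol; the styrene is used fresh because vinylphenols polymerise on standing.

Step 16
Reactants: 25 3-(TBSO)-6-(dimethoxymethyl)-2-[(2R)-5-methyl-2-(prop-1-en-2-yl)-5-(TESO)hexyl]-5-(TIPSO)phenol; 27 3-methoxy-4-vinylphenol
Product: 29 4-[(2S,4S)-7-(TBSO)-4-methoxy-8-[(2R)-5-methyl-2-(prop-1-en-2-yl)-5-(TESO)hexyl]-5-(TIPSO)chroman-2-yl]-3-methoxyphenol, via ortho-quinone methide 28 (not isolated)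
Conditions: (R)-3,3'-bis(2,4,6-triisopropylphenyl)-1,1'-binaphthyl-2,2'-diyl hydrogen phosphate (10 mol %), 27 (1.5 equiv), 5 Å MS, toluene, −40 °C
Reagents that add atoms: none
Why: Proposed new method: the phosphoric acid protonates one methoxy group of 25 and, helped by the neighbouring C8a hydroxyl, methanol is lost to give the 4-methoxy ortho-quinone methide 28, held as a hydrogen-bonded ion pair with the chiral phosphate; the styrene 27, a vinylogous enol through its para hydroxyl, attacks C4 with its terminal carbon C3 and O1 then closes on the benzylic carbon C2, an inverse-demand hetero-[4+2] addition that is concerted but strongly asynchronous. The closest known reactions are the achiral acid-promoted assembly of 4-alkoxy-2-arylchromans from salicylaldehydes, orthoformates and styrenes, and chiral phosphoric acid-catalysed [4+2] additions of ortho-quinone methides to hydroxystyrenes; new here is an acetal-derived, 4-alkoxy-substituted quinone methide under chiral-acid control. Ring C is closed in a formal [4+2] mode; in the stepwise limit the second bond forms by 6-exo-trig capture of the para-quinone-methide-like carbon C2 by O1, which also restores the aromaticity of ring A. C2 is set by the catalyst: the phosphate bridges the C8a oxygen of the heterodiene and the 4'-hydroxyl of 27 and so exposes one face of the styrene, while the remote chain centre has no influence. C4 is expected 2,4-cis from an endo-type arrangement of aryl and methoxy groups, but it is disposable because it becomes the carbonyl carbon. Regiochemistry is secured by the substrate: only the C8a hydroxyl is free, so the ring oxygen ends up next to C8, and the polarity of the partners (nucleophilic CH2 terminus, electrophilic C4) gives the 2-aryl and not the 3-aryl chroman. Weak acid, low temperature and sieves that bind methanol are meant to suppress the uncatalysed pathway, re-ionisation at C2 of the para-hydroxybenzylic ether and loss of methanol from C4; the isopropenyl group is far less nucleophilic than 27 and cannot reach C4.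

Step 17
Reactants: 29 4-[(2S,4S)-7-(TBSO)-4-methoxy-8-[(2R)-5-methyl-2-(prop-1-en-2-yl)-5-(TESO)hexyl]-5-(TIPSO)chroman-2-yl]-3-methoxyphenol
Product: 30 (2S,4S)-7-(TBSO)-2-[4-(TBSO)-2-methoxyphenyl]-4-methoxy-8-[(2R)-5-methyl-2-(prop-1-en-2-yl)-5-(TESO)hexyl]-5-(TIPSO)chromane
Conditions: TBSCl, imidazole, DMF, 0 °C → rt
Reagents that add atoms: tert-butyldimethylsilyl chloride, CC(C)(C)[Si](C)(C)Cl
Why: Silylation of the only free phenol; it removes the para-hydroxyl assistance that could reopen C2–O1 under acid and shields the phenol from the oxidant of step 19.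

Step 18
Reactants: 30 (2S,4S)-7-(TBSO)-2-[4-(TBSO)-2-methoxyphenyl]-4-methoxy-8-[(2R)-5-methyl-2-(prop-1-en-2-yl)-5-(TESO)hexyl]-5-(TIPSO)chromane
Product: 31 (2S)-7-(TBSO)-2-[4-(TBSO)-2-methoxyphenyl]-8-[(2R)-5-methyl-2-(prop-1-en-2-yl)-5-(TESO)hexyl]-5-(TIPSO)chroman-4-ol (both C4 epimers)
Conditions: pyridinium p-toluenesulfonate (cat.), THF/H2O 4:1, rt
Reagents that add atoms: water, O
Why: SN1 solvolysis of a benzylic methyl ether: the C4 cation is stabilised by the three oxygens of ring A and is captured by water, whereas ionisation at C2 is much less favourable once the 4'-oxygen is silylated. Either C4 epimer serves, since the centre is oxidised next.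

Step 19
Reactants: 31 (2S)-7-(TBSO)-2-[4-(TBSO)-2-methoxyphenyl]-8-[(2R)-5-methyl-2-(prop-1-en-2-yl)-5-(TESO)hexyl]-5-(TIPSO)chroman-4-ol (both C4 epimers)
Product: 32 (2S)-7-(TBSO)-2-[4-(TBSO)-2-methoxyphenyl]-8-[(2R)-5-methyl-2-(prop-1-en-2-yl)-5-(TESO)hexyl]-5-(TIPSO)-2,3-dihydro-4H-chromen-4-one
Conditions: Dess–Martin periodinane, pyridine, CH2Cl2, 0 °C → rt
Reagents that add atoms: none
Why: Dess–Martin oxidation of a secondary benzylic alcohol under buffered, essentially neutral conditions, so the new flavanone is not opened to the chalcone and C2 is kept; alkene, silyl ethers and the masked tertiary alcohol are inert.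

Step 20
Reactants: 32 (2S)-7-(TBSO)-2-[4-(TBSO)-2-methoxyphenyl]-8-[(2R)-5-methyl-2-(prop-1-en-2-yl)-5-(TESO)hexyl]-5-(TIPSO)-2,3-dihydro-4H-chromen-4-one
Product: 33 (2S)-5,7-dihydroxy-8-[(2R)-5-hydroxy-5-methyl-2-(prop-1-en-2-yl)hexyl]-2-(4-hydroxy-2-methoxyphenyl)-2,3-dihydro-4H-chromen-4-one
Conditions: Bu4NF, AcOH (1:1), THF, 0 °C → rt
Reagents that add atoms: none
Why: Global fluoride desilylation of three aryl silyl ethers and the tertiary TES ether; acetic acid protonates the phenoxides as they form, so the medium never becomes basic enough for retro-oxa-Michael opening and C2 should stay (S).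

## Compound list

1 | (4S)-4-benzyl-1,3-oxazolidin-2-one | O=C1N[C@@H](Cc2ccccc2)CO1 | starting material
2 | 3-methylbut-2-enoyl chloride | CC(C)=CC(=O)Cl | starting material
3 | lithium (4S)-4-benzyl-2-oxo-1,3-oxazolidin-3-ide | [Li]N1[C@@H](Cc2ccccc2)COC1=O | intermediate (not isolated)
4 | (4S)-4-benzyl-3-(3-methylbut-2-enoyl)-1,3-oxazolidin-2-one | CC(C)=CC(=O)N1[C@@H](Cc2ccccc2)COC1=O | intermediate
5 | 1-bromo-3-methylbut-2-ene | CC(C)=CCBr | starting material
6 | sodium (Z)-dienolate of 4 | C=C(C)/C=C(\O[Na])N1[C@@H](Cc2ccccc2)COC1=O | intermediate (not isolated)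
7 | (4S)-4-benzyl-3-[(2S)-5-methyl-2-(prop-1-en-2-yl)hex-4-enoyl]-1,3-oxazolidin-2-one | C=C(C)[C@H](CC=C(C)C)C(=O)N1[C@@H](Cc2ccccc2)COC1=O | intermediate
8 | (4S)-4-benzyl-3-[(2S)-2-[(3,3-dimethyloxiran-2-yl)methyl]-3-methylbut-3-enoyl]-1,3-oxazolidin-2-one, both epimers at the oxirane carbon | C=C(C)[C@H](CC1OC1(C)C)C(=O)N1[C@@H](Cc2ccccc2)COC1=O | intermediate
9 | (2S)-5-methyl-2-(prop-1-en-2-yl)hexane-1,5-diol | C=C(C)[C@H](CCC(C)(C)O)CO | intermediate
10 | (5S)-6-iodo-2-methyl-5-(prop-1-en-2-yl)hexan-2-ol | C=C(C)[C@H](CCC(C)(C)O)CI | intermediate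
11 | triethyl{[(5S)-6-iodo-2-methyl-5-(prop-1-en-2-yl)hexan-2-yl]oxy}silane | C=C(C)[C@H](CCC(C)(C)O[Si](CC)(CC)CC)CI | intermediate
12 | phloroglucinol (benzene-1,3,5-triol) | Oc1cc(O)cc(O)c1 | starting material
13 | 5-{[tri(propan-2-yl)silyl]oxy}benzene-1,3-diol | Oc1cc(O)cc(O[Si](C(C)C)(C(C)C)C(C)C)c1 | intermediate
14 | 1,3-bis(methoxymethoxy)-5-{[tri(propan-2-yl)silyl]oxy}benzene | COCOc1cc(OCOC)cc(O[Si](C(C)C)(C(C)C)C(C)C)c1 | intermediate
15 | 2,6-bis(methoxymethoxy)-4-{[tri(propan-2-yl)silyl]oxy}phenyllithium | [Li]c1c(OCOC)cc(O[Si](C(C)C)(C(C)C)C(C)C)cc1OCOC | intermediate (not isolated)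
16 | 2-iodo-1,3-bis(methoxymethoxy)-5-{[tri(propan-2-yl)silyl]oxy}benzene | COCOc1cc(O[Si](C(C)C)(C(C)C)C(C)C)cc(OCOC)c1I | intermediate
17 | [(2S)-5-methyl-2-(prop-1-en-2-yl)-5-(triethylsilyloxy)hexyl]zinc iodide | C=C(C)[C@H](CCC(C)(C)O[Si](CC)(CC)CC)C[Zn]I | intermediate (not isolated)
18 | 2-[(2R)-5-methyl-2-(prop-1-en-2-yl)-5-(triethylsilyloxy)hexyl]-1,3-bis(methoxymethoxy)-5-(triisopropylsilyloxy)benzene | C=C(C)[C@H](CCC(C)(C)O[Si](CC)(CC)CC)Cc1c(OCOC)cc(O[Si](C(C)C)(C(C)C)C(C)C)cc1OCOC | intermediate
19 | 4-lithio derivative of 18 (lithium between a methoxymethoxy group and the triisopropylsilyloxy group) | C=C(C)[C@H](CCC(C)(C)O[Si](CC)(CC)CC)Cc1c(OCOC)cc(O[Si](C(C)C)(C(C)C)C(C)C)c([Li])c1OCOC | intermediate (not isolated)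
20 | 2,4-bis(methoxymethoxy)-3-[(2R)-5-methyl-2-(prop-1-en-2-yl)-5-(triethylsilyloxy)hexyl]-6-(triisopropylsilyloxy)benzaldehyde | C=C(C)[C@H](CCC(C)(C)O[Si](CC)(CC)CC)Cc1c(OCOC)cc(O[Si](C(C)C)(C(C)C)C(C)C)c(C=O)c1OCOC | intermediate
21 | 3-[(2R)-5-methyl-2-(prop-1-en-2-yl)-5-(triethylsilyloxy)hexyl]-6-(triisopropylsilyloxy)-2,4-bis(trimethylsilyloxy)benzaldehyde | C=C(C)[C@H](CCC(C)(C)O[Si](CC)(CC)CC)Cc1c(O[Si](C)(C)C)cc(O[Si](C(C)C)(C(C)C)C(C)C)c(C=O)c1O[Si](C)(C)C | intermediate (not isolated)
22 | 2,4-dihydroxy-3-[(2R)-5-methyl-2-(prop-1-en-2-yl)-5-(triethylsilyloxy)hexyl]-6-(triisopropylsilyloxy)benzaldehyde | C=C(C)[C@H](CCC(C)(C)O[Si](CC)(CC)CC)Cc1c(O)cc(O[Si](C(C)C)(C(C)C)C(C)C)c(C=O)c1O | intermediate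
23 | 4-(tert-butyldimethylsilyloxy)-2-hydroxy-3-[(2R)-5-methyl-2-(prop-1-en-2-yl)-5-(triethylsilyloxy)hexyl]-6-(triisopropylsilyloxy)benzaldehyde | C=C(C)[C@H](CCC(C)(C)O[Si](CC)(CC)CC)Cc1c(O[Si](C)(C)C(C)(C)C)cc(O[Si](C(C)C)(C(C)C)C(C)C)c(C=O)c1O | intermediate
24 | trimethyl orthoformate | COC(OC)OC | starting material
25 | 3-(tert-butyldimethylsilyloxy)-6-(dimethoxymethyl)-2-[(2R)-5-methyl-2-(prop-1-en-2-yl)-5-(triethylsilyloxy)hexyl]-5-(triisopropylsilyloxy)phenol | C=C(C)[C@H](CCC(C)(C)O[Si](CC)(CC)CC)Cc1c(O[Si](C)(C)C(C)(C)C)cc(O[Si](C(C)C)(C(C)C)C(C)C)c(C(OC)OC)c1O | intermediate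
26 | 4-hydroxy-2-methoxybenzaldehyde | COc1cc(O)ccc1C=O | starting material
27 | 3-methoxy-4-vinylphenol | C=Cc1ccc(O)cc1OC | intermediate
28 | 3-(tert-butyldimethylsilyloxy)-6-(methoxymethylidene)-2-[(2R)-5-methyl-2-(prop-1-en-2-yl)-5-(triethylsilyloxy)hexyl]-5-(triisopropylsilyloxy)cyclohexa-2,4-dien-1-one (ortho-quinone methide, exocyclic alkene geometry not defined) | C=C(C)[C@H](CCC(C)(C)O[Si](CC)(CC)CC)CC1=C(O[Si](C)(C)C(C)(C)C)C=C(O[Si](C(C)C)(C(C)C)C(C)C)C(=COC)C1=O | intermediate (not isolated)
29 | 4-[(2S,4S)-7-(tert-butyldimethylsilyloxy)-4-methoxy-8-[(2R)-5-methyl-2-(prop-1-en-2-yl)-5-(triethylsilyloxy)hexyl]-5-(triisopropylsilyloxy)chroman-2-yl]-3-methoxyphenol (2,4-cis) | C=C(C)[C@H](CCC(C)(C)O[Si](CC)(CC)CC)Cc1c(O[Si](C)(C)C(C)(C)C)cc(O[Si](C(C)C)(C(C)C)C(C)C)c2c1O[C@H](c1ccc(O)cc1OC)C[C@@H]2OC | intermediate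
30 | (2S,4S)-7-(tert-butyldimethylsilyloxy)-2-[4-(tert-butyldimethylsilyloxy)-2-methoxyphenyl]-4-methoxy-8-[(2R)-5-methyl-2-(prop-1-en-2-yl)-5-(triethylsilyloxy)hexyl]-5-(triisopropylsilyloxy)chromane | C=C(C)[C@H](CCC(C)(C)O[Si](CC)(CC)CC)Cc1c(O[Si](C)(C)C(C)(C)C)cc(O[Si](C(C)C)(C(C)C)C(C)C)c2c1O[C@H](c1ccc(O[Si](C)(C)C(C)(C)C)cc1OC)C[C@@H]2OC | intermediate
31 | (2S)-7-(tert-butyldimethylsilyloxy)-2-[4-(tert-butyldimethylsilyloxy)-2-methoxyphenyl]-8-[(2R)-5-methyl-2-(prop-1-en-2-yl)-5-(triethylsilyloxy)hexyl]-5-(triisopropylsilyloxy)chroman-4-ol, both C4 epimers | C=C(C)[C@H](CCC(C)(C)O[Si](CC)(CC)CC)Cc1c(O[Si](C)(C)C(C)(C)C)cc(O[Si](C(C)C)(C(C)C)C(C)C)c2c1O[C@H](c1ccc(O[Si](C)(C)C(C)(C)C)cc1OC)CC2O | intermediate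
32 | (2S)-7-(tert-butyldimethylsilyloxy)-2-[4-(tert-butyldimethylsilyloxy)-2-methoxyphenyl]-8-[(2R)-5-methyl-2-(prop-1-en-2-yl)-5-(triethylsilyloxy)hexyl]-5-(triisopropylsilyloxy)-2,3-dihydro-4H-chromen-4-one | C=C(C)[C@H](CCC(C)(C)O[Si](CC)(CC)CC)Cc1c(O[Si](C)(C)C(C)(C)C)cc(O[Si](C(C)C)(C(C)C)C(C)C)c2c1O[C@H](c1ccc(O[Si](C)(C)C(C)(C)C)cc1OC)CC2=O | intermediate
33 | (2S)-5,7-dihydroxy-8-[(2R)-5-hydroxy-5-methyl-2-(prop-1-en-2-yl)hexyl]-2-(4-hydroxy-2-methoxyphenyl)-2,3-dihydro-4H-chromen-4-one | C=C(C)[C@H](CCC(C)(C)O)Cc1c(O)cc(O)c2c1O[C@H](c1ccc(O)cc1OC)CC2=O | target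

## Step count and least certain steps

Total step count: 20 (steps 1–6 chain fragment, 7–9 aryl iodide, 10–14 ring A aldehyde and acetal, 15 styrene, 16 cycloaddition, 17–20 end game).
Longest linear sequence: 16 steps (1–6, 10–14, 16–20).

**Step 16 (key step).** The most likely failure is poor enantiofacial discrimination, because an uncatalysed or loosely ion-paired pathway competes, together with erosion at C2 by acid-induced reopening of the para-hydroxybenzylic ether. The fallback uses known chemistry and moves stereocontrol from the cycloaddition to a resolution. It sets out from 25 and 27. An achiral acid (pyridinium p-toluenesulfonate, CH2Cl2) promotes the established chroman-forming addition and gives the cis-4-methoxyflavan as a mixture of C2 epimers F1. This is silylated to F2, hydrolysed to the flavan-4-ol mixture F3 and oxidised to the flavanone epimer mixture F4 under the conditions of steps 17–19. Kinetic resolution of F4 by asymmetric transfer hydrogenation with RuCl[(R,R)-TsDPEN](p-cymene) and HCO2H/Et3N is expected to reduce the (2R)-epimer to the cis-(2R,4R)-flavan-4-ol F5 and leave the (2S)-ketone, which is 32, where the route is rejoined. Should the catalyst prefer the other epimer, its mirror image is used, or the reduced (2S)-alcohol, a component of 31, is oxidised as in step 19. F5 can be recycled by oxidation and base equilibration of C2 through the chalcone, which returns F4.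

**Step 10.** The likely failure is slow transmetalation and reductive elimination at the di-ortho-alkoxy aryl centre with a β-branched alkyl group, so that protodemetalation of 17 and reduction of 16 take over; partial vinyl migration during the radical zinc insertion is a second risk. The fallback changes the organometallic partner and how it is made. It sets out from 11: iodine–lithium exchange with t-BuLi at −78 °C and trapping with 9-methoxy-9-borabicyclo[3.3.1]nonane give the borate complex F6, which is coupled with 16 by a B-alkyl Suzuki–Miyaura reaction (PdCl2(dppf), K3PO4, DMF/THF) and returns to the route at 18.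

**Step 11.** The likely failure is sluggish deprotonation next to the bulky silyloxy group, with migration of silicon from oxygen to the lithiated carbon or metalation of the allylic methyl group at the temperature needed. The fallback replaces deprotonation by halogen–metal exchange. It sets out from 18: bromination with N-bromosuccinimide (MeCN, −20 °C; only one kind of ring position is open) gives the aryl bromide F7, and exchange with t-BuLi at −78 °C followed by DMF returns to the route at 20.

**Step 12.** The likely failure is loss of the tertiary TES ether or attack of the activated aldehyde or the methoxymethyl fragment on the electron-rich ring before both acetals are gone. The fallback changes the order and the way the formyl group is introduced. It sets out from 18: the methoxymethyl ethers are cleaved at the arene stage, where no aldehyde is present, to give the resorcinol F8; magnesium-mediated ortho-formylation of the phenol (MgCl2, Et3N, paraformaldehyde, MeCN, reflux) can reach only the two equivalent positions ortho to a hydroxyl and returns to the route at 22.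

**Step 18.** The likely failure is elimination from the C4 cation to the flav-3-ene instead of capture by water, or partial loss of silyl groups on prolonged exposure to acid. The fallback is oxidative instead of hydrolytic. It sets out from 30: 2,3-dichloro-5,6-dicyano-1,4-benzoquinone in wet CH2Cl2 abstracts the benzylic hydride at C4, and the resulting oxocarbenium ion is hydrolysed directly to the ketone. This returns to the route at 32 and passes through no new isolated compound.

## Further compounds

F1 | step 16 | 2,4-cis-4-methoxyflavan 29 together with its (2R,4R)-isomer (mixture of C2 epimers) | C=C(C)[C@H](CCC(C)(C)O[Si](CC)(CC)CC)Cc1c(O[Si](C)(C)C(C)(C)C)cc(O[Si](C(C)C)(C(C)C)C(C)C)c2c1OC(c1ccc(O)cc1OC)CC2OC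
F2 | step 16 | 4'-O-tert-butyldimethylsilyl ether of F1 (mixture of C2 epimers) | C=C(C)[C@H](CCC(C)(C)O[Si](CC)(CC)CC)Cc1c(O[Si](C)(C)C(C)(C)C)cc(O[Si](C(C)C)(C(C)C)C(C)C)c2c1OC(c1ccc(O[Si](C)(C)C(C)(C)C)cc1OC)CC2OC
F3 | step 16 | flavan-4-ol from F2 (mixture of C2 and C4 epimers) | C=C(C)[C@H](CCC(C)(C)O[Si](CC)(CC)CC)Cc1c(O[Si](C)(C)C(C)(C)C)cc(O[Si](C(C)C)(C(C)C)C(C)C)c2c1OC(c1ccc(O[Si](C)(C)C(C)(C)C)cc1OC)CC2O
F4 | step 16 | fully silylated flavanone as a mixture of 32 and its (2R)-epimer | C=C(C)[C@H](CCC(C)(C)O[Si](CC)(CC)CC)Cc1c(O[Si](C)(C)C(C)(C)C)cc(O[Si](C(C)C)(C(C)C)C(C)C)c2c1OC(c1ccc(O[Si](C)(C)C(C)(C)C)cc1OC)CC2=O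
F5 | step 16 | (2R,4R)-7-(tert-butyldimethylsilyloxy)-2-[4-(tert-butyldimethylsilyloxy)-2-methoxyphenyl]-8-[(2R)-5-methyl-2-(prop-1-en-2-yl)-5-(triethylsilyloxy)hexyl]-5-(triisopropylsilyloxy)chroman-4-ol | C=C(C)[C@H](CCC(C)(C)O[Si](CC)(CC)CC)Cc1c(O[Si](C)(C)C(C)(C)C)cc(O[Si](C(C)C)(C(C)C)C(C)C)c2c1O[C@@H](c1ccc(O[Si](C)(C)C(C)(C)C)cc1OC)C[C@H]2O
F6 | step 10 | lithium 9-methoxy-9-[(2S)-5-methyl-2-(prop-1-en-2-yl)-5-(triethylsilyloxy)hexyl]-9-borabicyclo[3.3.1]nonan-9-uide | [Li+].C=C(C)[C@H](CCC(C)(C)O[Si](CC)(CC)CC)C[B-]1(OC)C2CCCC1CCC2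
F7 | step 11 | 1-bromo-3-[(2R)-5-methyl-2-(prop-1-en-2-yl)-5-(triethylsilyloxy)hexyl]-2,4-bis(methoxymethoxy)-6-(triisopropylsilyloxy)benzene | C=C(C)[C@H](CCC(C)(C)O[Si](CC)(CC)CC)Cc1c(OCOC)cc(O[Si](C(C)C)(C(C)C)C(C)C)c(Br)c1OCOC
F8 | step 12 | 2-[(2R)-5-methyl-2-(prop-1-en-2-yl)-5-(triethylsilyloxy)hexyl]-5-(triisopropylsilyloxy)benzene-1,3-diol | C=C(C)[C@H](CCC(C)(C)O[Si](CC)(CC)CC)Cc1c(O)cc(O[Si](C(C)C)(C(C)C)C(C)C)cc1O
F0 | step 18 | none | none
A1 | alternative 1 | (2S)-2-[4-(tert-butyldimethylsilyloxy)-2-methoxyphenyl]-6-[(3R)-1-(2,2-dimethyl-4-oxo-4H-1,3-dioxin-6-yl)-6-methyl-3-(prop-1-en-2-yl)-6-(triethylsilyloxy)heptyl]-2,3-dihydro-4H-pyran-4-one | C=C(C)[C@H](CCC(C)(C)O[Si](CC)(CC)CC)CC(C1=CC(=O)OC(C)(C)O1)C1=CC(=O)C[C@@H](c2ccc(O[Si](C)(C)C(C)(C)C)cc2OC)O1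
A2 | alternative 1 | (2S)-2-[4-(tert-butyldimethylsilyloxy)-2-methoxyphenyl]-5,7-dihydroxy-8-[(2R)-5-methyl-2-(prop-1-en-2-yl)-5-(triethylsilyloxy)hexyl]-2,3-dihydro-4H-chromen-4-one | C=C(C)[C@H](CCC(C)(C)O[Si](CC)(CC)CC)Cc1c(O)cc(O)c2c1O[C@H](c1ccc(O[Si](C)(C)C(C)(C)C)cc1OC)CC2=O
A3 | alternative 2 | 3-[(4-methoxybenzyl)oxy]cyclobut-2-en-1-one | O=C1C=C(OCc2ccc(OC)cc2)C1
A4 | alternative 2 | triethyl{[(5R)-2-methyl-5-(prop-1-en-2-yl)-8-(triisopropylsilyloxy)oct-7-yn-2-yl]oxy}silane | C=C(C)[C@H](CCC(C)(C)O[Si](CC)(CC)CC)CC#CO[Si](C(C)C)(C(C)C)C(C)C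
A5 | alternative 2 | (R)-limonene, (4R)-1-methyl-4-(prop-1-en-2-yl)cyclohex-1-ene | C=C(C)[C@@H]1CCC(C)=CC1
A6 | alternative 2 | 5-[(4-methoxybenzyl)oxy]-2-[(2R)-5-methyl-2-(prop-1-en-2-yl)-5-(triethylsilyloxy)hexyl]-3-(triisopropylsilyloxy)phenol | C=C(C)[C@H](CCC(C)(C)O[Si](CC)(CC)CC)Cc1c(O)cc(OCc2ccc(OC)cc2)cc1O[Si](C(C)C)(C(C)C)C(C)C
A7 | alternative 3 | 3-(tert-butyldimethylsilyloxy)-6-iodo-2-[(2R)-5-methyl-2-(prop-1-en-2-yl)-5-(triethylsilyloxy)hexyl]-5-(triisopropylsilyloxy)phenol | C=C(C)[C@H](CCC(C)(C)O[Si](CC)(CC)CC)Cc1c(O[Si](C)(C)C(C)(C)C)cc(O[Si](C(C)C)(C(C)C)C(C)C)c(I)c1O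
A8 | alternative 3 | tert-butyl(4-ethynyl-3-methoxyphenoxy)dimethylsilane | C#Cc1ccc(O[Si](C)(C)C(C)(C)C)cc1OC
A9 | alternative 3 | 7-(tert-butyldimethylsilyloxy)-2-[4-(tert-butyldimethylsilyloxy)-2-methoxyphenyl]-8-[(2R)-5-methyl-2-(prop-1-en-2-yl)-5-(triethylsilyloxy)hexyl]-5-(triisopropylsilyloxy)-4H-chromen-4-one | C=C(C)[C@H](CCC(C)(C)O[Si](CC)(CC)CC)Cc1c(O[Si](C)(C)C(C)(C)C)cc(O[Si](C(C)C)(C(C)C)C(C)C)c2c1OC(c1ccc(O[Si](C)(C)C(C)(C)C)cc1OC)=CC2=O
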